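At early times the winter run climbed in a nearly straight line, its reading at 120 s being twice the one at 60.0 s, and the meeting took that run as its starting point for the flasks and questions below.

| flask | starting material | partner | protic impurity | free catalyst | remark | time |
|---|---|---|---|---|---|---|
| winter | 0.51 M | 0.69 M | 0.138 M | 23 mM | run made earlier |  |
| alder | 0.46 M | 0.690 M | 0.400 M | 23 mM |  | 5.0 min |
| cedar | 0.46 M | 0.690 M | 0.138 M | 30 mM |  | 5.0 min |
| ash | 0.46 M | 0.690 M | 0.138 M | 23 mM |  | 5.0 min |
| elm | 0.15 M | 3.00 M | 0.138 M | 23 mM |  | 5.0 min |
| oak | 0.25 M | 2.00 M | 0.100 M | 23 mM |  | 5.0 min |

winter run (percent of the starting material charged): time / s: product / % = 10.0: 3.0; 15.0: 3.4; 30.0: 7.6; 60.0: 12.9; 120: 24.0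

(each reading ± 0.5 percentage points)

- no earlier run changes the charge of free catalyst; that part of a forecast is a guess
- no earlier run changes the charge of protic impurity; that part of a forecast is a guess

* all flasks from highest to lowest amount of product, in percent of the starting material charged, at 5.0 min (alder / cedar / ash / elm / oak)
* the amount of product, in percent of the starting material charged of the flask you put first, at 5.0 min
* the amount of product, in percent of the starting material charged of the flask you put last, at 5.0 min

The maker of the forecast ranked the flasks elm > oak > cedar > ash > alder, giving 92% for the first (range 65% to 98%) and 33% for the last (range 17% to 48%), and said of the impurity: “I guess that the protic impurity retards the reaction, possibly by tying up catalyst.”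

I, keeping the minutes, answered that no run so far had varied the impurity, so that any view of it was a guess, and offered mine as a way of reckoning: suppose that each protic impurity destroys one starting material early on, count that step as finished, and reckon with the starting material it leaves free. The number for this is 87.0% in alder, the impurity share, meaning protic impurity charged over starting material charged, with the impurity as limiting reagent of that loss. So by this reckoning, which is an estimate, alder is left with 13.0% free and elm with 8.00%, against 70.0% for cedar and ash and 60.0% for oak. I therefore committed to cedar first, since it has more catalyst than ash at the same share, though the catalyst part was a guess too, and to alder and elm at the foot, whereas the forecast had elm at the head.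

The flasks gave cedar > oak > ash > elm > alder, with 46.4% for cedar and 11.0% for alder, while elm, first in the forecast, gave 20.7%, which is above the free share I had reckoned for it.

    partner + free catalyst → catalyst intermediate A (k = 16.0 M⁻¹ min⁻¹)
    starting material + catalyst intermediate A → catalyst intermediate B (k = 17.0 M⁻¹ min⁻¹)
    catalyst intermediate B → free catalyst + product (k = 270 min⁻¹)
    free catalyst → spent catalyst (k = 0.0850 min⁻¹)
    starting material + protic impurity → quenched substrate (k = 21.0 M⁻¹ min⁻¹)
    2 starting material → homo dimer (k = 0.370 M⁻¹ min⁻¹)

In alder, quenched substrate stood at 84.7% at 5.00 min against the 87.0% that the charge of impurity allows, and the run with that loss taken away proves its weight: alder's product goes from 11.0% to 50.3%, the largest single effect, which recovers 44% of what is missing.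

The same flask as alder but charged with 1.8 M of starting material has a share of 22.2%, and that neighbour flask came to 22.2% quenched substrate at 5.00 min, with 19.0% product and 52.2% homo dimer.

The earlier runs and the new flask stem from a simulated flask on assumed constants; noise was put on by code.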